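Remark on the chemistry: the target SMILES contains no stereocentre and no configurationally stable axis, so the compound is achiral; "single enantiomer" is met by construction and no stereocontrol is planned.

## Analysis of the target

The target is a depside: two hexasubstituted benzene rings joined by one aryl ester. Ring A is numbered C1 (CO2Me), C2 (CH3), C3 (Cl), C4 (O-acyl), C5 (CH3), C6 (OH). Ring B is numbered C1′ (bearing the ester carbonyl C7′), C2′ (CH3), C3′ (Cl), C4′ (OH), C5′ (CHO), C6′ (OH). The inter-ring link is O4–C7′(=O)–C1′.

There is no stereocentre; the C6–OH and C6′–OH are each hydrogen-bonded to an ortho ester carbonyl, and the C5′ aldehyde is chelated between two phenols. The sensitive groups are: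
- the aryl ester, a salicylate-type ester whose leaving group is a chlorophenoxide, so it is cleaved by alkoxide, hydroxide and amines;
- the aldehyde;
- two aryl C–Cl bonds, which rule out hydrogenolytic deprotection;
- three free phenols.

The synthesis is hard for two reasons. First, the O4–C7′ bond joins a carbonyl flanked by CH3 and OH to an oxygen flanked by CH3 and Cl, so four ortho substituents surround one C–O bond. Second, the two rings are so alike that Cl and CHO must be placed on ring B without touching ring A.

The feature that invites the key move is the pattern of ring B: acyl at C1′, methyl at C2′, oxygen at C4′ and C6′. This is exactly the folding pattern of a linear 3,5,7-triketo acid closed by an aldol bond C1′–C2′. Ring B can therefore be grown on O4 from an acyclic chain, and the ester is made while the acyl carbon is still an unhindered ketene carbon.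

## Retrosynthetic reasoning

**14 to 12 (C5′–CHO bond).** In 12, C5′ is the only ring carbon in the whole molecule that still bears hydrogen, and it lies between two phenolic oxygens. An electrophilic formylation is therefore regiochemically forced. Placing the aldehyde last also spares it the chlorination and the thermal and basic conditions of the earlier steps.

**12 to 11 (C3′–Cl bond).** Ring A of 11 has no ring hydrogen, so electrophilic chlorination can only occur on ring B. Of its two open sites, C3′ (ortho to the free C4′–OH, para to the chelated C6′–OH, next to the C2′ methyl) is the innately preferred one. Chlorinating before formylating uses this preference to reserve C5′ for the formyl group.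

**11 to 7 + 2 (key disconnection: O4–C7′ and C1′–C2′ together).** Both bonds are cut at once, so ring B disappears into the acyclic diketo-dioxinone 7 and the depside problem disappears with it. In the forward direction 7 must lose its dioxinone ring by cycloreversion to give acylketene 8. The C4–OH of 2 must add to 8 to give the triketo ester 9. Then 9 must close by aldol addition (via 10) and dehydrate to the aromatic ring. The gain is that the hindered ester is formed at an sp carbon before any ortho substituent exists on the acyl side. No protecting group is needed anywhere in the route.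

**7 to 5 to 3 (two chain C–C bonds).** The eight-carbon chain of 7 is assembled by two successive acetylations. The first is at the γ-carbon of the dienolate 4 of dioxinone 3. The second is at the terminal carbon of dianion 6 of keto-dioxinone 5. Each acidity difference directs the new bond to the chain terminus.

**2 to 1 (C3–Cl bond).** Phenol 2 is one chlorination away from the commercial ester 1, whose only ring hydrogen is at the required carbon.

## Alternatives that were turned down

**Alternative 1:** (textbook) Disconnection of the acyl–oxygen bond O4–C7′ alone, between two finished rings. The forward key step is a dehydrative esterification (trifluoroacetic anhydride or a carbodiimide) of 3-chloro-5-formyl-4,6-dihydroxy-2-methylbenzoic acid A1 with phenol 2. It was turned down for three reasons: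
- A1 itself needs about five steps from an orsellinate ester: a formylation that must be steered between two open positions, a chlorination, and an ester cleavage that must spare the aldehyde.
- The activated carboxyl of A1 lies between CH3 and OH and must meet an oxygen between CH3 and Cl, so the tetrahedral intermediate is crowded on both sides.
- With free C4′/C6′ hydroxyls the activated acid acylates itself, so the dibenzyl ether A2 would be needed. Hydrogenolytic debenzylation after coupling endangers two aryl C–Cl bonds and the aldehyde.

The hardest bond would be made last, with the most hindered partners, in a longer sequence.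

**Alternative 2:** Biosynthesis-type pseudo-dimer followed by C–H oxidation; the bond cut is the C–O of the formyl group, and both rings are traced to one monomer. In the forward direction 2 is hydrolysed to acid A3, A3 is esterified with 2 to the tetramethyl depside A4, and the C5′ methyl of A4 (flanked by two free phenols) is oxidised to the aldehyde through an ortho-quinone methide (DDQ in aqueous dioxane, or anodically). It was turned down for three reasons:
- A4 carries four aryl methyl groups, and the C5 methyl of ring A is also ortho to a phenol.
- Quinone methides from rings bearing an ester and a chlorine form only at high potential and are intercepted at the benzyl alcohol or ether stage or dimerise, so a second oxidation is needed.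
- Making A4 still requires the hindered esterification of alternative 1.

The route would carry two uncertain steps instead of one.

**Alternative 3:** Disconnection of the aryl–oxygen bond C4–O4 of ring A. The forward key step is O-arylation of the carboxylate of A1 by the unsymmetrical diaryliodonium salt A5 (ligand coupling at iodine). The idea is attractive because the carboxylate attacks iodine and ortho-substituted aryl groups transfer readily. It was turned down for four reasons:
- Ring A must arrive without O4, so the cheap ester 1, which already holds that oxygen, is useless and a hexasubstituted iodoarene must be built from scratch.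
- The free phenols of A1 and A5 are oxidised or arylated by iodine(III).
- The mesityl dummy group is not clearly differentiated from an aryl group that is itself di-ortho-substituted.
- A1 is still required in full.

Key step: step 4

## Route

Step 1
Reactants: 1 methyl 2,4-dihydroxy-3,6-dimethylbenzoate
Product: 2 methyl 3-chloro-4,6-dihydroxy-2,5-dimethylbenzoate
Conditions: SO2Cl2 (1.05 equiv), Et2O, 0 °C to rt
Reagents that add atoms: sulfuryl chloride, O=S(=O)(Cl)Cl
Why: Electrophilic aromatic chlorination; the only ring C–H of 1 is ortho to the free 4-OH and para to the chelated 2-OH, so one equivalent of reagent should give a single monochloride, and the low temperature should suppress ipso attack at the methyl-bearing carbons.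

Step 2
Reactants: 3 2,2,6-trimethyl-4H-1,3-dioxin-4-one
Product: 5 2,2-dimethyl-6-(2-oxopropyl)-4H-1,3-dioxin-4-one, via lithium dienolate 4 (not isolated)
Conditions: 3 (2 equiv), LiHMDS (2 equiv), THF, −78 °C; AcCl (1 equiv), −78 °C; 1 M HCl
Reagents that add atoms: acetyl chloride, CC(=O)Cl
Why: γ-Deprotonation gives the vinylogous enolate 4, which is C-acylated at its γ-carbon by the acid chloride (vinylogous Claisen-type acylation); the second equivalent of 4 takes up the more acidic product proton, which should prevent double acylation.

Step 3
Reactants: 5 2,2-dimethyl-6-(2-oxopropyl)-4H-1,3-dioxin-4-one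
Product: 7 6-(2,4-dioxopentyl)-2,2-dimethyl-4H-1,3-dioxin-4-one, via dilithium dianion 6 (not isolated)
Conditions: LDA (2.2 equiv), THF, −78 °C; MeC(O)N(OMe)Me (1.0 equiv), −78 to −40 °C; 1 M HCl
Reagents that add atoms: N-methoxy-N-methylacetamide, CC(=O)N(C)OC
Why: Dianion 6 reacts at its last-formed, most basic terminal carbon (γ-acylation of a β-dicarbonyl dianion), and the chelated tetrahedral adduct of the N-methoxy-N-methylamide should persist until the acidic quench, so the product is not exposed to enolate in the flask.

Step 4
Reactants: 7 6-(2,4-dioxopentyl)-2,2-dimethyl-4H-1,3-dioxin-4-one; 2 methyl 3-chloro-4,6-dihydroxy-2,5-dimethylbenzoate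
Product: 11 methyl 3-chloro-4-[(2,4-dihydroxy-6-methylbenzoyl)oxy]-6-hydroxy-2,5-dimethylbenzoate, via acylketene 8 (not isolated), via aryl triketo ester 9 (not isolated), via aldol adduct 10 (not isolated)
Conditions: 2 (1.5 equiv), PhMe, 110 °C, 7 added slowly; then Et3N, CH2Cl2, 0 °C to rt; then TFA, rt
Reagents that add atoms: none
Why: Heating 7 triggers a retro-hetero-Diels–Alder reaction that releases acetone and the acylketene 8; the free C4–OH of 2 adds to the sp-hybridised ketene carbon through a six-membered, carbonyl-assisted transition state and gives the aryl 3,5,7-trioxooctanoate 9, so the O4–C7′ ester bond is made before any ortho substituent exists on the acyl side. Triethylamine then enolises 9, and the carbon between the ester and the first ketone (future C1′) adds to the terminal methyl ketone (future C2′) in a favoured 6-(enolendo)-exo-trig aldol closure to 10, which acid dehydrates to the aromatic ring B of 11. The closest known reaction type is the dioxinone thermolysis, ketene trapping and late-stage aldol aromatisation sequence to resorcylate esters, together with the acetoacetylation of phenols by dioxinone-derived acylketenes. No stereocentre has to be controlled, because the two stereocentres of 10 are erased on aromatisation. Site selectivity on 2 should come from the substrate: the C6–OH is locked in a hydrogen bond to the methyl ester carbonyl and flanked by CO2Me and CH3, which leaves O4–H as the only free phenol. The step needs intermolecular capture of 8 to beat capture by its own enolised diketone, which an excess of 2 at high concentration and slow addition of 7 should secure. It also needs aldol closure to beat Claisen closure or lactonisation with loss of the aryloxide; an amine base in an aprotic solvent, without magnesium or alkoxide, is the regime in which triketo esters close by the aldol mode.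

Step 5
Reactants: 11 methyl 3-chloro-4-[(2,4-dihydroxy-6-methylbenzoyl)oxy]-6-hydroxy-2,5-dimethylbenzoate
Product: 12 methyl 3-chloro-4-[(3-chloro-4,6-dihydroxy-2-methylbenzoyl)oxy]-6-hydroxy-2,5-dimethylbenzoate
Conditions: SO2Cl2 (1.0 equiv), Et2O–CH2Cl2, 0 °C
Reagents that add atoms: sulfuryl chloride, O=S(=O)(Cl)Cl
Why: Electrophilic chlorination can only occur on ring B because ring A has no ring hydrogen; C3′ (ortho to the free C4′–OH, para to the chelated C6′–OH, next to the methyl group) is the usual first site of halogenation in 2,4-dihydroxy-6-methylbenzoyl rings, whereas the carbon between the two hydroxyls reacts more slowly.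

Step 6
Reactants: 12 methyl 3-chloro-4-[(3-chloro-4,6-dihydroxy-2-methylbenzoyl)oxy]-6-hydroxy-2,5-dimethylbenzoate
Product: 14 methyl 3-chloro-4-[(3-chloro-5-formyl-4,6-dihydroxy-2-methylbenzoyl)oxy]-6-hydroxy-2,5-dimethylbenzoate, via chloro methyl ether 13 (not isolated)
Conditions: Cl2CHOMe (2 equiv), TiCl4 (4 equiv), CH2Cl2, 0 °C to rt; then 1 M HCl, 0 °C
Reagents that add atoms: dichloromethyl methyl ether, COC(Cl)Cl; water, O
Why: Rieche formylation (Friedel–Crafts alkylation by the titanium-activated methoxychlorocarbenium ion to 13, hydrolysed to the aldehyde on work-up); C5′ is the only ring C–H left in 12 and is ortho to two titanium-bound phenoxides, so the regiochemistry is fixed by the substrate and the product is the target.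

## Compound list

1 | methyl 2,4-dihydroxy-3,6-dimethylbenzoate (atraric acid) | COC(=O)c1c(C)cc(O)c(C)c1O | starting material
2 | methyl 3-chloro-4,6-dihydroxy-2,5-dimethylbenzoate | COC(=O)c1c(C)c(Cl)c(O)c(C)c1O | intermediate
3 | 2,2,6-trimethyl-4H-1,3-dioxin-4-one | CC1=CC(=O)OC(C)(C)O1 | starting material
4 | lithium 2,2-dimethyl-6-methylidene-6H-1,3-dioxin-4-olate (dienolate of 3; not isolated) | [Li+].[O-]C1=CC(=C)OC(C)(C)O1 | intermediate
5 | 2,2-dimethyl-6-(2-oxopropyl)-4H-1,3-dioxin-4-one | CC(=O)CC1=CC(=O)OC(C)(C)O1 | intermediate
6 | dilithium 2,2-dimethyl-6-(2-oxidoprop-2-en-1-ylidene)-6H-1,3-dioxin-4-olate (dianion of 5; not isolated) | [Li+].[Li+].C=C([O-])C=C1C=C([O-])OC(C)(C)O1 | intermediate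
7 | 6-(2,4-dioxopentyl)-2,2-dimethyl-4H-1,3-dioxin-4-one | CC(=O)CC(=O)CC1=CC(=O)OC(C)(C)O1 | intermediate
8 | oct-1-ene-1,3,5,7-tetrone (acylketene; not isolated) | CC(=O)CC(=O)CC(=O)C=C=O | intermediate
9 | methyl 3-chloro-6-hydroxy-2,5-dimethyl-4-[(3,5,7-trioxooctanoyl)oxy]benzoate (not isolated) | COC(=O)c1c(C)c(Cl)c(OC(=O)CC(=O)CC(=O)CC(C)=O)c(C)c1O | intermediate
10 | methyl 3-chloro-6-hydroxy-4-[(2-hydroxy-2-methyl-4,6-dioxocyclohexane-1-carbonyl)oxy]-2,5-dimethylbenzoate (mixture of stereoisomers and tautomers; not isolated) | COC(=O)c1c(C)c(Cl)c(OC(=O)C2C(=O)CC(=O)CC2(C)O)c(C)c1O | intermediate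
11 | methyl 3-chloro-4-[(2,4-dihydroxy-6-methylbenzoyl)oxy]-6-hydroxy-2,5-dimethylbenzoate | COC(=O)c1c(C)c(Cl)c(OC(=O)c2c(C)cc(O)cc2O)c(C)c1O | intermediate
12 | methyl 3-chloro-4-[(3-chloro-4,6-dihydroxy-2-methylbenzoyl)oxy]-6-hydroxy-2,5-dimethylbenzoate | COC(=O)c1c(C)c(Cl)c(OC(=O)c2c(C)c(Cl)c(O)cc2O)c(C)c1O | intermediate
13 | methyl 3-chloro-4-({3-chloro-5-[chloro(methoxy)methyl]-4,6-dihydroxy-2-methylbenzoyl}oxy)-6-hydroxy-2,5-dimethylbenzoate (racemic; not isolated) | COC(=O)c1c(C)c(Cl)c(OC(=O)c2c(C)c(Cl)c(O)c(C(Cl)OC)c2O)c(C)c1O | intermediate
14 | methyl 3-chloro-4-[(3-chloro-5-formyl-4,6-dihydroxy-2-methylbenzoyl)oxy]-6-hydroxy-2,5-dimethylbenzoate (CNP0249536.0) | COC(=O)c1c(C)c(Cl)c(OC(=O)c2c(C)c(Cl)c(O)c(C=O)c2O)c(C)c1O | target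

## Step count and least certain steps

Total step count: 6. Longest linear sequence: 5 steps (steps 2, 3, 4, 5 and 6 from 3); step 1 is a one-step branch from 1.

**Step 4 (key step).** Two processes may defeat it. During thermolysis, the ketene may be captured by the enol oxygen of its own diketone, or may dimerise, faster than it is captured by a phenol that is flanked by CH3 and Cl and is fairly acidic. After capture, the amine may expel the aryloxide (return to the ketene, or Claisen or lactone closure at the activated aryl ester) faster than the aldol closure occurs. The fallback reverses the order of ring formation and acylation. It sets out from 7, which with Et3N in CH2Cl2 at room temperature should aromatise with retention of the dioxinone ring (vinylogous aldol closure and dehydration) to 7-hydroxy-2,2,5-trimethyl-4H-1,3-benzodioxin-4-one F1. Irradiation of F1 (about 300 nm, CH2Cl2, room temperature) in the presence of 2 should expel acetone and generate the quinoketene 3-hydroxy-5-methyl-6-(oxomethylidene)cyclohexa-2,4-dien-1-one F2. The O4–H of 2 captures F2, and the route is rejoined at 11. In this variant no acyclic aryl ester meets base, and the acylating species cannot cyclise on itself.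

**Step 3.** Proton transfer from the enolisable amide to the strongly basic terminal carbanion, O-acylation, and self-condensation of the sensitive product during isolation may erode the material balance. The fallback replaces dianion chemistry by soft enolisation. It sets out from 3, whose dienolate 4 is acylated with allyl 3-chloro-3-oxopropanoate F3 (made from mono-allyl malonate and oxalyl chloride) to give allyl 4-(2,2-dimethyl-4-oxo-4H-1,3-dioxin-6-yl)-3-oxobutanoate F4. MgCl2/pyridine and acetyl chloride should acylate F4 at the doubly activated carbon to give allyl 2-acetyl-4-(2,2-dimethyl-4-oxo-4H-1,3-dioxin-6-yl)-3-oxobutanoate F5. Pd(PPh3)4 and morpholine then remove the allyl group with decarboxylation, and the route is rejoined at 7.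

**Step 5.** Poor site selectivity between C3′ and C5′, or over-chlorination of ring B, may occur because both open positions are activated by two oxygens, and the isomers would be hard to separate. The fallback fixes the chlorine on the acyclic chain. It sets out from 7, which with N-chlorosuccinimide (1 equiv, CH2Cl2) should be chlorinated at the most acidic, largely enolised methylene between the two ketones to give 6-(3-chloro-2,4-dioxopentyl)-2,2-dimethyl-4H-1,3-dioxin-4-one F6. F6 is taken through the conditions of step 4 with 2; the chlorinated chain carbon becomes C3′, and the route is rejoined at 12.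

**Step 6.** Electrophilic substitution may be sluggish at a carbon of a ring that bears an ester and a chlorine, and long exposure to the Lewis acid may cleave the depside ester. The fallback uses a boron template instead of a carbocationic electrophile. It sets out from 12, which with phenylboronic acid and paraformaldehyde (catalytic propionic acid, toluene, reflux with azeotropic removal of water) should give the benzodioxaborin F7, methyl 3-chloro-4-[(8-chloro-5-hydroxy-7-methyl-2-phenyl-4H-1,3,2-benzodioxaborin-6-carbonyl)oxy]-6-hydroxy-2,5-dimethylbenzoate. Exchange with propane-1,3-diol releases the hydroxymethyl compound F8, methyl 3-chloro-4-{[3-chloro-4,6-dihydroxy-5-(hydroxymethyl)-2-methylbenzoyl]oxy}-6-hydroxy-2,5-dimethylbenzoate. MnO2 in CH2Cl2 oxidises F8 to the aldehyde, and the route is rejoined at 14.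

## Further compounds

F1 | step 4 | 7-hydroxy-2,2,5-trimethyl-4H-1,3-benzodioxin-4-one | Cc1cc(O)cc2OC(C)(C)OC(=O)c12
F2 | step 4 | 3-hydroxy-5-methyl-6-(oxomethylidene)cyclohexa-2,4-dien-1-one | CC1=CC(O)=CC(=O)C1=C=O
F3 | step 3 | allyl 3-chloro-3-oxopropanoate | C=CCOC(=O)CC(Cl)=O
F4 | step 3 | allyl 4-(2,2-dimethyl-4-oxo-4H-1,3-dioxin-6-yl)-3-oxobutanoate | C=CCOC(=O)CC(=O)CC1=CC(=O)OC(C)(C)O1
F5 | step 3 | allyl 2-acetyl-4-(2,2-dimethyl-4-oxo-4H-1,3-dioxin-6-yl)-3-oxobutanoate | C=CCOC(=O)C(C(C)=O)C(=O)CC1=CC(=O)OC(C)(C)O1
F6 | step 5 | 6-(3-chloro-2,4-dioxopentyl)-2,2-dimethyl-4H-1,3-dioxin-4-one | CC(=O)C(Cl)C(=O)CC1=CC(=O)OC(C)(C)O1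
F7 | step 6 | methyl 3-chloro-4-[(8-chloro-5-hydroxy-7-methyl-2-phenyl-4H-1,3,2-benzodioxaborin-6-carbonyl)oxy]-6-hydroxy-2,5-dimethylbenzoate | COC(=O)c1c(C)c(Cl)c(OC(=O)c2c(C)c(Cl)c3OB(c4ccccc4)OCc3c2O)c(C)c1O
F8 | step 6 | methyl 3-chloro-4-{[3-chloro-4,6-dihydroxy-5-(hydroxymethyl)-2-methylbenzoyl]oxy}-6-hydroxy-2,5-dimethylbenzoate | COC(=O)c1c(C)c(Cl)c(OC(=O)c2c(C)c(Cl)c(O)c(CO)c2O)c(C)c1O
A1 | alternative 1 | 3-chloro-5-formyl-4,6-dihydroxy-2-methylbenzoic acid | Cc1c(Cl)c(O)c(C=O)c(O)c1C(=O)O
A2 | alternative 1 | 4,6-bis(benzyloxy)-3-chloro-5-formyl-2-methylbenzoic acid | Cc1c(Cl)c(OCc2ccccc2)c(C=O)c(OCc2ccccc2)c1C(=O)O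
A3 | alternative 2 | 3-chloro-4,6-dihydroxy-2,5-dimethylbenzoic acid | Cc1c(Cl)c(O)c(C)c(O)c1C(=O)O
A4 | alternative 2 | methyl 3-chloro-4-[(3-chloro-4,6-dihydroxy-2,5-dimethylbenzoyl)oxy]-6-hydroxy-2,5-dimethylbenzoate | COC(=O)c1c(C)c(Cl)c(OC(=O)c2c(C)c(Cl)c(O)c(C)c2O)c(C)c1O
A5 | alternative 3 | (2-chloro-5-hydroxy-4-methoxycarbonyl-3,6-dimethylphenyl)(2,4,6-trimethylphenyl)iodonium trifluoromethanesulfonate | COC(=O)c1c(C)c(Cl)c([I+]c2c(C)cc(C)cc2C)c(C)c1O.[O-]S(=O)(=O)C(F)(F)F
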